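**Strategy.** The dihydrochalcone is cut at the C(alpha)–C(beta) bond of the propanone chain into a chroman methyl ketone and a prenylated isovanillin-type aldehyde. The dihydropyran ring (O1, C2, C3, C4, C4a, C8a) is made from a 2,2-dimethyl-2,3-dihydrobenzofuran that carries an iodomethyl group on C3. A primary radical at that carbon attacks the electron-rich ipso carbon of the phloroglucinol ring (future C4a), and the 1,2-aryl shift inserts the CH2 as C4. This turns the five-membered ring into the chroman in one operation at the correct oxidation level. The key step exploits the C4–C4a aryl–methylene bond and the three oxygen substituents ortho and para to C4a.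

Key step: step 7

Remark: compounds 7–11 and 18 each carry one stereocentre (11 two), are formed as racemates and lead to an achiral target, so their SMILES carry no stereodescriptors. 3-Chloro-3-methylbut-1-yne, tributyl(3-methylbut-2-en-1-yl)stannane and 3-bromo-4,5-dihydroxybenzaldehyde are taken as commercial.

**Route**

Step 1
Reactants: 1 2,4,6-trihydroxyacetophenone
Product: 2 1-(2,4,6-trihydroxy-3-iodophenyl)ethan-1-one
Conditions: NIS (1.0 equiv), MeCN, −20 to 0 °C
Reagents that add atoms: N-iodosuccinimide, O=C1CCC(=O)N1I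
Why: Electrophilic aromatic iodination, in which the two free ring positions are equivalent and strongly activated, so one equivalent of reagent at low temperature should stop at the monoiodide.

Step 2
Reactants: 2 1-(2,4,6-trihydroxy-3-iodophenyl)ethan-1-one; 3 3-chloro-3-methylbut-1-yne
Product: 4 1-[2,6-dihydroxy-3-iodo-4-(2-methylbut-3-yn-2-yloxy)phenyl]ethan-1-one
Conditions: DBU (1.1 equiv), CuCl2·2H2O (1 mol%), MeCN, −5 to 0 °C
Reagents that add atoms: none
Why: Copper-catalysed propargylic etherification of the most acidic, non-chelated para hydroxyl, the two ortho hydroxyls being held by hydrogen bonds to the acetyl carbonyl; this fixes the future ring oxygen para to the acyl group.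

Step 3
Reactants: 4 1-[2,6-dihydroxy-3-iodo-4-(2-methylbut-3-yn-2-yloxy)phenyl]ethan-1-one
Product: 5 1-[3-iodo-2,6-bis(methoxymethoxy)-4-(2-methylbut-3-yn-2-yloxy)phenyl]ethan-1-one
Conditions: NaH (2.2 equiv), DMF, 0 °C; MOMCl (2.4 equiv), 0 °C to rt
Reagents that add atoms: chloromethyl methyl ether, COCCl
Why: Williamson-type O-alkylation of both phenoxides gives MOM acetals that mask the chelating phenols for the borane, radical and aldol steps and come off under mild acid at the end.

Step 4
Reactants: 5 1-[3-iodo-2,6-bis(methoxymethoxy)-4-(2-methylbut-3-yn-2-yloxy)phenyl]ethan-1-one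
Product: 6 1-[4,6-bis(methoxymethoxy)-2,2-dimethyl-3-methylidene-2,3-dihydro-1-benzofuran-5-yl]ethan-1-one
Conditions: Pd(OAc)2 (5 mol%), PPh3 (10 mol%), HCO2Na (1.5 equiv), Bu4NCl, DMF, 60 °C
Reagents that add atoms: none
Why: Reductive Heck-type cyclisation (oxidative addition into C–I, 5-exo-dig syn-carbopalladation of the alkyne, hydride transfer from formate) closes the dihydrofuran ring and leaves an exocyclic alkene that cannot move into the ring because C2 is quaternary.

Step 5
Reactants: 6 1-[4,6-bis(methoxymethoxy)-2,2-dimethyl-3-methylidene-2,3-dihydro-1-benzofuran-5-yl]ethan-1-one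
Product: 8 1-[3-(hydroxymethyl)-4,6-bis(methoxymethoxy)-2,2-dimethyl-2,3-dihydro-1-benzofuran-5-yl]ethan-1-one (racemic), via B-alkyl-9-BBN adduct 7 (not isolated)
Conditions: 9-BBN (1.5 equiv), THF, 0 °C to rt; then 30% H2O2, aq. NaOH, 0 °C
Reagents that add atoms: hydrogen peroxide, OO; 9-borabicyclo[3.3.1]nonane, B1C2CCCC1CCC2 (boron carrier in 7 only)
Why: Brown hydroboration–oxidation places boron and then oxygen on the terminal CH2 of the 1,1-disubstituted alkene, the bulky borane should spare the twisted, doubly ortho-substituted aryl ketone, and the new C3 stereocentre is formed as a racemate that is erased in step 7.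

Step 6
Reactants: 8 1-[3-(hydroxymethyl)-4,6-bis(methoxymethoxy)-2,2-dimethyl-2,3-dihydro-1-benzofuran-5-yl]ethan-1-one
Product: 9 1-[3-(iodomethyl)-4,6-bis(methoxymethoxy)-2,2-dimethyl-2,3-dihydro-1-benzofuran-5-yl]ethan-1-one (racemic)
Conditions: I2 (1.3 equiv), PPh3 (1.3 equiv), imidazole (2.5 equiv), CH2Cl2, 0 °C to rt
Reagents that add atoms: iodine, II
Why: Appel-type iodination of the primary alcohol under imidazole buffering, which keeps the MOM acetals intact and gives the radical precursor.

Step 7
Reactants: 9 1-[3-(iodomethyl)-4,6-bis(methoxymethoxy)-2,2-dimethyl-2,3-dihydro-1-benzofuran-5-yl]ethan-1-one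
Product: 13 1-[5,7-bis(methoxymethoxy)-2,2-dimethyl-3,4-dihydro-2H-chromen-6-yl]ethan-1-one, via primary alkyl radical 10 (not isolated), via spirocyclohexadienyl radical 11 (not isolated), via chroman-3-yl radical 12 (not isolated)
Conditions: (Me3Si)3SiH (1.3 equiv) and AIBN (0.3 equiv) added by syringe pump over 10 h to 9 in degassed toluene (0.005 M), 110 °C
Reagents that add atoms: none
Why: Iodine abstraction by the silyl radical gives primary radical 10, which adds to the ipso carbon of the arene (C3a of the benzofuran) to give the spiro[2.5]octadienyl radical 11, whose spin sits on three oxygen-bearing carbons; cleavage of the old C3–C3a bond then gives the secondary chroman-3-yl radical 12, which takes hydrogen from the silane. This is the neophyl (1,2-aryl) rearrangement in its ring-expanding form, the aryl counterpart of the Dowd–Beckwith ring expansion, known for (2,3-dihydrobenzofuran-3-yl)methyl radicals. The six-membered ring is closed by 3-exo-trig ipso attack followed by beta-scission, so the exocyclic CH2 becomes C4 and the five-membered ring grows by one carbon. No stereocentre is formed, and the racemic centre of 9 becomes the C3 methylene. The step needs the aryl shift to outrun hydrogen transfer to 10; high dilution, slow addition of a silane that donates hydrogen more slowly than a stannane, and 110 °C should secure this, while the change from a primary to a secondary radical and the release of strain of the fused five-membered ring make the shift downhill. The hindered aryl ketone and the MOM acetals should be inert to silyl radicals while the iodide is present.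

Step 8
Reactants: 14 3-bromo-4,5-dihydroxybenzaldehyde
Product: 15 3-bromo-5-hydroxy-4-methoxybenzaldehyde
Conditions: MeI (1.05 equiv), Li2CO3 (1.0 equiv), DMF, 40 °C
Reagents that add atoms: iodomethane, CI
Why: Regioselective Williamson methylation, since the hydroxyl para to the formyl group and ortho to bromine is the more acidic one and the weak base ionises only it.

Step 9
Reactants: 15 3-bromo-5-hydroxy-4-methoxybenzaldehyde; 16 tributyl(3-methylbut-2-en-1-yl)stannane
Product: 17 3-hydroxy-4-methoxy-5-(3-methylbut-2-en-1-yl)benzaldehyde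
Conditions: Pd(PPh3)4 (5 mol%), DMF, 100 °C
Reagents that add atoms: none
Why: Stille coupling transfers the allyl group at its alpha carbon to give the linear prenyl arene and tolerates the free phenol and the aldehyde.

Step 10
Reactants: 13 1-[5,7-bis(methoxymethoxy)-2,2-dimethyl-3,4-dihydro-2H-chromen-6-yl]ethan-1-one; 17 3-hydroxy-4-methoxy-5-(3-methylbut-2-en-1-yl)benzaldehyde
Product: 19 (E)-1-[5,7-bis(methoxymethoxy)-2,2-dimethyl-3,4-dihydro-2H-chromen-6-yl]-3-[3-hydroxy-4-methoxy-5-(3-methylbut-2-en-1-yl)phenyl]prop-2-en-1-one, via aldol adduct 18 (not isolated)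
Conditions: KOH (6 equiv), EtOH/H2O, rt, 48 h; then dilute HCl to pH 5, 0 °C
Reagents that add atoms: none
Why: Claisen–Schmidt condensation of the methyl ketone enolate with the non-enolisable aldehyde followed by E1cB loss of water gives the trans enone, and with both ortho oxygens protected no flavanone can form.

Step 11
Reactants: 19 (E)-chalcone
Product: 20 1-[5,7-bis(methoxymethoxy)-2,2-dimethyl-3,4-dihydro-2H-chromen-6-yl]-3-[3-hydroxy-4-methoxy-5-(3-methylbut-2-en-1-yl)phenyl]propan-1-one
Conditions: H2 (1 atm), RhCl(PPh3)3 (5 mol%), benzene/EtOH 1:1, rt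
Reagents that add atoms: none
Why: Homogeneous hydrogenation with Wilkinson's catalyst should reduce the disubstituted enone C=C while leaving the trisubstituted prenyl alkene, the ketone and the arenes untouched.

Step 12
Reactants: 20 bis-MOM dihydrochalcone
Product: 21 1-(5,7-dihydroxy-2,2-dimethyl-3,4-dihydro-2H-chromen-6-yl)-3-[3-hydroxy-4-methoxy-5-(3-methylbut-2-en-1-yl)phenyl]propan-1-one (CNP0408176.0)
Conditions: 3 M aq. HCl, MeOH, 45 °C
Reagents that add atoms: none
Why: Acid-catalysed transacetalisation to methanol removes both MOM groups; the prenyl group has no ortho hydroxyl to cyclise onto and the chroman ether should be stable at this acidity.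

**Compound list**

1 | 2,4,6-trihydroxyacetophenone | CC(=O)c1c(O)cc(O)cc1O | starting material
2 | 1-(2,4,6-trihydroxy-3-iodophenyl)ethan-1-one | CC(=O)c1c(O)cc(O)c(I)c1O | intermediate
3 | 3-chloro-3-methylbut-1-yne | CC(C)(Cl)C#C | starting material
4 | 1-[2,6-dihydroxy-3-iodo-4-(2-methylbut-3-yn-2-yloxy)phenyl]ethan-1-one | CC(=O)c1c(O)cc(OC(C)(C)C#C)c(I)c1O | intermediate
5 | 1-[3-iodo-2,6-bis(methoxymethoxy)-4-(2-methylbut-3-yn-2-yloxy)phenyl]ethan-1-one | CC(=O)c1c(OCOC)cc(OC(C)(C)C#C)c(I)c1OCOC | intermediate
6 | 1-[4,6-bis(methoxymethoxy)-2,2-dimethyl-3-methylidene-2,3-dihydro-1-benzofuran-5-yl]ethan-1-one | CC(=O)c1c(OCOC)cc2OC(C)(C)C(=C)c2c1OCOC | intermediate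
7 | 1-[3-(9-borabicyclo[3.3.1]nonan-9-ylmethyl)-4,6-bis(methoxymethoxy)-2,2-dimethyl-2,3-dihydro-1-benzofuran-5-yl]ethan-1-one (racemic, not isolated) | CC(=O)c1c(OCOC)cc2OC(C)(C)C(CB3C4CCCC3CCC4)c2c1OCOC | intermediate
8 | 1-[3-(hydroxymethyl)-4,6-bis(methoxymethoxy)-2,2-dimethyl-2,3-dihydro-1-benzofuran-5-yl]ethan-1-one (racemic) | CC(=O)c1c(OCOC)cc2OC(C)(C)C(CO)c2c1OCOC | intermediate
9 | 1-[3-(iodomethyl)-4,6-bis(methoxymethoxy)-2,2-dimethyl-2,3-dihydro-1-benzofuran-5-yl]ethan-1-one (racemic) | CC(=O)c1c(OCOC)cc2OC(C)(C)C(CI)c2c1OCOC | intermediate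
10 | [5-acetyl-4,6-bis(methoxymethoxy)-2,2-dimethyl-2,3-dihydro-1-benzofuran-3-yl]methyl radical (not isolated) | CC(=O)c1c(OCOC)cc2OC(C)(C)C([CH2])c2c1OCOC | intermediate
11 | spiro[2.5]octadienyl radical with the cyclopropane fused to the dihydrofuran ring, one resonance form drawn (not isolated) | CC(=O)C1=C(OCOC)C23CC2C(C)(C)O[C]3C=C1OCOC | intermediate
12 | 6-acetyl-5,7-bis(methoxymethoxy)-2,2-dimethylchroman-3-yl radical (not isolated) | CC(=O)c1c(OCOC)cc2OC(C)(C)[CH]Cc2c1OCOC | intermediate
13 | 1-[5,7-bis(methoxymethoxy)-2,2-dimethyl-3,4-dihydro-2H-chromen-6-yl]ethan-1-one | CC(=O)c1c(OCOC)cc2OC(C)(C)CCc2c1OCOC | intermediate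
14 | 3-bromo-4,5-dihydroxybenzaldehyde | Oc1c(O)cc(C=O)cc1Br | starting material
15 | 3-bromo-5-hydroxy-4-methoxybenzaldehyde | COc1c(O)cc(C=O)cc1Br | intermediate
16 | tributyl(3-methylbut-2-en-1-yl)stannane | CCCC[Sn](CCCC)(CCCC)CC=C(C)C | starting material
17 | 3-hydroxy-4-methoxy-5-(3-methylbut-2-en-1-yl)benzaldehyde | COc1c(O)cc(C=O)cc1CC=C(C)C | intermediate
18 | 1-[5,7-bis(methoxymethoxy)-2,2-dimethylchroman-6-yl]-3-hydroxy-3-[3-hydroxy-4-methoxy-5-(3-methylbut-2-en-1-yl)phenyl]propan-1-one (racemic, not isolated) | COc1c(O)cc(C(O)CC(=O)c2c(OCOC)cc3OC(C)(C)CCc3c2OCOC)cc1CC=C(C)C | intermediate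
19 | (E)-1-[5,7-bis(methoxymethoxy)-2,2-dimethyl-3,4-dihydro-2H-chromen-6-yl]-3-[3-hydroxy-4-methoxy-5-(3-methylbut-2-en-1-yl)phenyl]prop-2-en-1-one | COc1c(O)cc(/C=C/C(=O)c2c(OCOC)cc3OC(C)(C)CCc3c2OCOC)cc1CC=C(C)C | intermediate
20 | 1-[5,7-bis(methoxymethoxy)-2,2-dimethyl-3,4-dihydro-2H-chromen-6-yl]-3-[3-hydroxy-4-methoxy-5-(3-methylbut-2-en-1-yl)phenyl]propan-1-one | COc1c(O)cc(CCC(=O)c2c(OCOC)cc3OC(C)(C)CCc3c2OCOC)cc1CC=C(C)C | intermediate
21 | 1-(5,7-dihydroxy-2,2-dimethyl-3,4-dihydro-2H-chromen-6-yl)-3-[3-hydroxy-4-methoxy-5-(3-methylbut-2-en-1-yl)phenyl]propan-1-one | COc1c(O)cc(CCC(=O)c2c(O)cc3c(c2O)CCC(C)(C)O3)cc1CC=C(C)C | target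

**Step count and risks**

Total step count: 12. Longest linear sequence: 10 (steps 1–7, then 10–12).

Steps most likely to fail:

Step 7. Hydrogen transfer to the primary radical may be faster than the aryl shift, which would give the unrearranged 3-methyl dihydrobenzofuran; fragmentation of the rearranged radical by loss of the aryloxy group is a lesser concern. The fallback sets out from alkene 6 and keeps the ring expansion but makes it cationic. PhI(OH)OTs (Koser's reagent) in 95% MeOH at rt should add to the exocyclic alkene and trigger an oxidative 1,2-aryl shift to 6-acetyl-5,7-bis(methoxymethoxy)-2,2-dimethylchroman-3(4H)-one F1. Condensation with p-toluenesulfonylhydrazide in EtOH should occur only at this unhindered ketone and give the tosylhydrazone F2. Reduction with catecholborane in CHCl3 followed by NaOAc·3H2O then removes the carbonyl and returns to the route at 13.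

Step 5. The borane may reduce the aryl ketone in competition with a slow hydroboration of the hindered alkene. The fallback sets out from 5 and bypasses 6. Semihydrogenation over Pd/CaCO3 poisoned with Pb(OAc)2 and quinoline (H2, EtOAc, rt) gives 1-[3-iodo-2,6-bis(methoxymethoxy)-4-(2-methylbut-3-en-2-yloxy)phenyl]ethan-1-one F3, which is kept cold to avoid Claisen rearrangement. Treatment with Bu3SnH under a stream of dry air in toluene at 0 °C to rt should give aryl radical 5-exo-trig cyclisation, capture of the primary radical by oxygen faster than any aryl shift, and reduction of the hydroperoxide, returning to the route at alcohol 8.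

Step 2. Site selectivity may be lost in the O-alkylation of the hindered iodinated triol, with attack at an ortho hydroxyl or at ring carbon. The fallback sets out from 1 and changes the order so that the ether is made on the symmetric, unhindered triol. Compounds 1 and 3 under the same DBU/CuCl2·2H2O conditions give 1-[2,6-dihydroxy-4-(2-methylbut-3-yn-2-yloxy)phenyl]ethan-1-one F4. NaH/MOMCl in DMF gives 1-[2,6-bis(methoxymethoxy)-4-(2-methylbut-3-yn-2-yloxy)phenyl]ethan-1-one F5. Monoiodination at one of the two equivalent ring positions with NIS and catalytic CF3CO2H in MeCN at 0 °C returns to the route at 5.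

Further compounds
F1 | step 7 | 6-acetyl-5,7-bis(methoxymethoxy)-2,2-dimethylchroman-3(4H)-one | CC(=O)c1c(OCOC)cc2OC(C)(C)C(=O)Cc2c1OCOC
F2 | step 7 | N'-[6-acetyl-5,7-bis(methoxymethoxy)-2,2-dimethylchroman-3-ylidene]-4-methylbenzenesulfonohydrazide | CC(=O)c1c(OCOC)cc2OC(C)(C)C(=NNS(=O)(=O)c3ccc(C)cc3)Cc2c1OCOC
F3 | step 5 | 1-[3-iodo-2,6-bis(methoxymethoxy)-4-(2-methylbut-3-en-2-yloxy)phenyl]ethan-1-one | CC(=O)c1c(OCOC)cc(OC(C)(C)C=C)c(I)c1OCOC
F4 | step 2 | 1-[2,6-dihydroxy-4-(2-methylbut-3-yn-2-yloxy)phenyl]ethan-1-one | CC(=O)c1c(O)cc(OC(C)(C)C#C)cc1O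
F5 | step 2 | 1-[2,6-bis(methoxymethoxy)-4-(2-methylbut-3-yn-2-yloxy)phenyl]ethan-1-one | CC(=O)c1c(OCOC)cc(OC(C)(C)C#C)cc1OCOC
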